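The plan disconnects the bond between C2 of the propenyl unit (the fully substituted enol-ether carbon) and the cresol ring C. It exploits the fact that the phenolic oxygen of ring C and the oxygen of the CH2OH group on C2 are separated by only four carbons, so that a single silicon atom can bridge them. An intramolecular Heck reaction of the resulting tethered aryl iodide should, in one operation, form the C2–aryl bond, close a temporary seven-membered dioxasilepine and turn the (E)-disubstituted enol ether into the (Z)-trisubstituted one. The precursor is the diisopropylsilylene diether linking 2-iodo-5-methylphenol to the (E)-3-alkoxyallyl alcohol made from (S)-1-(7-methoxy-2,2-dimethyl-2H-chromen-6-yl)ethanol.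

Key step: step 7

Remarks on the chemistry:
- Ring A is the benzene ring of the chromene, ring B its pyran ring, and ring C the 2-hydroxy-4-methylphenyl ring. C1 (O–CH=), C2 (fully substituted) and C3 (CH2OH) are the propenyl carbons.
- The target SMILES is read as (S) at the benzylic carbon and (Z) at the enol ether (alkoxy cis to CH2OH, trans to ring C).
- Every compound from 7 onward is assumed to be acid-labile, so base-washed glassware and Et3N-deactivated silica are used. For the same reason the final fluoride cleavage is run without added acid.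

Step 1
Reactants: 1 3-methoxyphenol; 2 3-methylbut-2-enal
Product: 5 7-methoxy-2,2-dimethyl-2H-chromene, via benzodioxaborin 3 (not isolated), via ortho-quinone methide 4 (not isolated)
Conditions: PhB(OH)2 (1 equiv), AcOH, toluene, reflux, Dean–Stark
Reagents that add atoms: none
Why: Boronate-templated ortho-condensation of the phenol with the enal gives a benzodioxaborin that fragments to an ortho-quinone methide, which closes by oxa-6π electrocyclisation (phenol–enal chromenylation), and attack at the unhindered phenol carbon para to OMe should place the methoxy group at C7.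

Step 2
Reactants: 5 7-methoxy-2,2-dimethyl-2H-chromene
Product: 6 1-(7-methoxy-2,2-dimethyl-2H-chromen-6-yl)ethan-1-one
Conditions: AcCl (1.1 equiv), AlCl3 (1.1 equiv), CH2Cl2, −78 °C, inverse addition of 5; cold aqueous NaHCO3
Reagents that add atoms: acetyl chloride, CC(=O)Cl
Why: Friedel–Crafts acylation should go to C6 of ring A, which is para to the ring oxygen, ortho to OMe and less hindered than C8, and running it at −78 °C with the preformed acyl chloride–AlCl3 complex lets C-acylation outrun acid-induced dimerisation at the C3=C4 bond.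

Step 3
Reactants: 6 1-(7-methoxy-2,2-dimethyl-2H-chromen-6-yl)ethan-1-one
Product: 7 (1S)-1-(7-methoxy-2,2-dimethyl-2H-chromen-6-yl)ethan-1-ol
Conditions: RuCl(p-cymene)[(S,S)-TsDPEN] (1 mol %), HCO2Na (5 equiv), H2O/MeOH 1:1, 40 °C
Reagents that add atoms: none
Why: Noyori–Ikariya asymmetric transfer hydrogenation: the (S,S)-TsDPEN ruthenium hydride delivers hydride to the Re face of the aryl methyl ketone through its CH/π-organised six-membered transition state, which sets the (S) carbinol centre, while the C3=C4 alkene is inert and the near-neutral formate medium does not ionise the electron-rich benzylic alcohol.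

Step 4
Reactants: 7 (1S)-1-(7-methoxy-2,2-dimethyl-2H-chromen-6-yl)ethan-1-ol; 8 methyl prop-2-ynoate
Product: 9 methyl (2E)-3-[(1S)-1-(7-methoxy-2,2-dimethyl-2H-chromen-6-yl)ethoxy]prop-2-enoate
Conditions: 8 (1.5 equiv), N-methylmorpholine (1.5 equiv), CH2Cl2, rt
Reagents that add atoms: none
Why: Amine-catalysed oxa-Michael addition of an alcohol to a propiolate gives the (E)-β-alkoxyacrylate selectively, and since the carbinol C–O bond is not broken the (S) centre is carried over unchanged.

Step 5
Reactants: 9 methyl (2E)-3-[(1S)-1-(7-methoxy-2,2-dimethyl-2H-chromen-6-yl)ethoxy]prop-2-enoate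
Product: 11 (2E)-3-[(1S)-1-(7-methoxy-2,2-dimethyl-2H-chromen-6-yl)ethoxy]prop-2-en-1-ol, via enal 10 (not isolated)
Conditions: iBu2AlH (2.5 equiv), CH2Cl2, −78 °C; aqueous potassium sodium tartrate (KNaC4H4O6)
Reagents that add atoms: none
Why: iBu2AlH reduces the ester of a β-alkoxyacrylate in the 1,2 sense through the enal to the allylic alcohol without touching the enol ether or its (E) geometry, and the basic tartrate work-up protects the acid-labile γ-alkoxyallyl alcohol.

Step 6
Reactants: 12 2-iodo-5-methylphenol; 11 (2E)-3-[(1S)-1-(7-methoxy-2,2-dimethyl-2H-chromen-6-yl)ethoxy]prop-2-en-1-ol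
Product: 14 (2-iodo-5-methylphenoxy){[(2E)-3-[(1S)-1-(7-methoxy-2,2-dimethyl-2H-chromen-6-yl)ethoxy]prop-2-en-1-yl]oxy}di(propan-2-yl)silane, via aryloxychlorosilane 13 (not isolated)
Conditions: iPr2SiCl2 (1.1 equiv), Et3N (3 equiv), CH2Cl2, 0 °C, slow addition of 12; then 11 (0.9 equiv), DMAP (0.1 equiv), 0 °C → rt
Reagents that add atoms: dichlorodi(propan-2-yl)silane, CC(C)[Si](Cl)(Cl)C(C)C
Why: Sequential silylation with a dichlorosilane, the standard assembly of unsymmetrical silylene diethers: the phenol displaces the first chloride, the less reactive aryloxychlorosilane is then captured by the primary alcohol under DMAP catalysis, and excess amine keeps the enol ether away from HCl.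

Step 7
Reactants: 14 (2-iodo-5-methylphenoxy){[(2E)-3-[(1S)-1-(7-methoxy-2,2-dimethyl-2H-chromen-6-yl)ethoxy]prop-2-en-1-yl]oxy}di(propan-2-yl)silane
Product: 17 (5Z)-5-{[(1S)-1-(7-methoxy-2,2-dimethyl-2H-chromen-6-yl)ethoxy]methylidene}-8-methyl-2,2-di(propan-2-yl)-4,5-dihydro-1,3,2-benzodioxasilepine, via arylpalladium iodide 15 (not isolated), via alkylpalladium iodide 16 (not isolated)
Conditions: Pd(OAc)2 (10 mol %), PPh3 (25 mol %), 1,2,2,6,6-pentamethylpiperidine (3 equiv), MeCN (0.01 M), 80 °C
Reagents that add atoms: none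
Why: Proposed new method: zerovalent palladium inserts into the carbon–iodine bond of ring C to give 15, the aryl–palladium bond adds syn across the (E)-enol ether with aryl to C2 and palladium to C1 to give 16, and after rotation about the exocyclic C1–C2 bond the only β-hydrogen (on C2) is lost by syn β-hydride elimination, the amine taking up hydrogen iodide. The closest known reactions are silicon-tethered intramolecular Mizoroki–Heck cyclisations and the stereospecific Heck arylation of 1,2-disubstituted alkenes, while a silylene diether tether closing a seven-membered ring onto an enol ether is the untested part. The one new ring, the dioxasilepine, closes 7-exo-trig because the O–Si–O tether holds the aryl over C2, whereas 8-endo attack at C1 is geometrically worse and, with iodide kept on palladium, also electronically disfavoured since the aryl prefers the carbon β to the enol-ether oxygen. No stereocentre is created; the alkene geometry is controlled by the (E) configuration of 14, because syn addition followed by syn elimination must place the alkoxy group cis to CH2O and trans to the aryl, that is (Z). High dilution suppresses intermolecular arylation of the chromene C3=C4 bond, and the hindered, poorly coordinating amine limits reduction of 15 and leaves the aryl silyl ether intact.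

Step 8
Reactants: 17 (5Z)-5-{[(1S)-1-(7-methoxy-2,2-dimethyl-2H-chromen-6-yl)ethoxy]methylidene}-8-methyl-2,2-di(propan-2-yl)-4,5-dihydro-1,3,2-benzodioxasilepine
Product: 18 2-[(1Z)-3-hydroxy-1-{(1S)-1-(7-methoxy-2,2-dimethyl-2H-chromen-6-yl)ethoxy}prop-1-en-2-yl]-5-methylphenol (CNP0279099.1)
Conditions: Bu4NF (2.5 equiv), THF, 0 °C; aqueous KH2PO4/K2HPO4 buffer (pH 7)
Reagents that add atoms: none
Why: Fluoride-induced desilylation cleaves both Si–O bonds of the silylene diether, and because no acid is present the liberated phenol cannot cyclise onto the enol ether, whose (Z) geometry and (S) centre are not involved.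

Compound list
1 | 3-methoxyphenol | COc1cccc(O)c1 | starting material
2 | 3-methylbut-2-enal | CC(C)=CC=O | starting material
3 | 7-methoxy-4-(2-methylprop-1-en-1-yl)-2-phenyl-4H-1,3,2-benzodioxaborin (racemic) | COc1ccc2c(c1)OB(c1ccccc1)OC2C=C(C)C | intermediate
4 | 3-methoxy-6-(3-methylbut-2-en-1-ylidene)cyclohexa-2,4-dien-1-one | COC1=CC(=O)C(=CC=C(C)C)C=C1 | intermediate
5 | 7-methoxy-2,2-dimethyl-2H-chromene | COc1ccc2c(c1)OC(C)(C)C=C2 | intermediate
6 | 1-(7-methoxy-2,2-dimethyl-2H-chromen-6-yl)ethan-1-one | COc1cc2c(cc1C(C)=O)C=CC(C)(C)O2 | intermediate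
7 | (1S)-1-(7-methoxy-2,2-dimethyl-2H-chromen-6-yl)ethan-1-ol | COc1cc2c(cc1[C@H](C)O)C=CC(C)(C)O2 | intermediate
8 | methyl prop-2-ynoate (methyl propiolate) | C#CC(=O)OC | starting material
9 | methyl (2E)-3-[(1S)-1-(7-methoxy-2,2-dimethyl-2H-chromen-6-yl)ethoxy]prop-2-enoate | COc1cc2c(cc1[C@H](C)O/C=C/C(=O)OC)C=CC(C)(C)O2 | intermediate
10 | (2E)-3-[(1S)-1-(7-methoxy-2,2-dimethyl-2H-chromen-6-yl)ethoxy]prop-2-enal | COc1cc2c(cc1[C@H](C)O/C=C/C=O)C=CC(C)(C)O2 | intermediate
11 | (2E)-3-[(1S)-1-(7-methoxy-2,2-dimethyl-2H-chromen-6-yl)ethoxy]prop-2-en-1-ol | COc1cc2c(cc1[C@H](C)O/C=C/CO)C=CC(C)(C)O2 | intermediate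
12 | 2-iodo-5-methylphenol | Cc1ccc(I)c(O)c1 | starting material
13 | chloro(2-iodo-5-methylphenoxy)di(propan-2-yl)silane | Cc1ccc(I)c(O[Si](Cl)(C(C)C)C(C)C)c1 | intermediate
14 | (2-iodo-5-methylphenoxy){[(2E)-3-[(1S)-1-(7-methoxy-2,2-dimethyl-2H-chromen-6-yl)ethoxy]prop-2-en-1-yl]oxy}di(propan-2-yl)silane | COc1cc2c(cc1[C@H](C)O/C=C/CO[Si](C(C)C)(C(C)C)Oc1cc(C)ccc1I)C=CC(C)(C)O2 | intermediate
15 | arylpalladium iodide from insertion of palladium into the carbon–iodine bond of 14 (phosphine ligands omitted) | COc1cc2c(cc1[C@H](C)O/C=C/CO[Si](C(C)C)(C(C)C)Oc1cc(C)ccc1[Pd]I)C=CC(C)(C)O2 | intermediate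
16 | α-alkoxyalkylpalladium iodide, the syn 7-exo adduct with palladium on C1 and ring C on C2 (phosphine ligands omitted; either alkene face may react, so the two new centres are drawn without descriptors) | COc1cc2c(cc1[C@H](C)OC([Pd]I)C1CO[Si](C(C)C)(C(C)C)Oc3cc(C)ccc13)C=CC(C)(C)O2 | intermediate
17 | (5Z)-5-{[(1S)-1-(7-methoxy-2,2-dimethyl-2H-chromen-6-yl)ethoxy]methylidene}-8-methyl-2,2-di(propan-2-yl)-4,5-dihydro-1,3,2-benzodioxasilepine | COc1cc2c(cc1[C@H](C)O/C=C1\CO[Si](C(C)C)(C(C)C)Oc3cc(C)ccc13)C=CC(C)(C)O2 | intermediate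
18 | 2-[(1Z)-3-hydroxy-1-{(1S)-1-(7-methoxy-2,2-dimethyl-2H-chromen-6-yl)ethoxy}prop-1-en-2-yl]-5-methylphenol | COc1cc2c(cc1[C@H](C)O/C=C(\CO)c1ccc(C)cc1O)C=CC(C)(C)O2 | target

Total step count: 8.
Longest linear sequence: 8 steps (1 → 18); 8 and 12 are purchased and enter at steps 4 and 6.

Steps most likely to fail

Step 7 (proposed new method). The 7-exo carbopalladation may be slow. That would allow reductive loss of iodine from the arylpalladium intermediate, insertion in the 8-endo sense, palladium hydride re-addition that moves the double bond toward the silyloxy carbon, or Si–O cleavage before ring closure. The fallback uses known chemistry and forms the enol-ether C–O bond instead of the C2–aryl bond. It sets out from 12 and 7 and comes back to the route at 18.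
- 12 is silylated (iPr3SiCl, imidazole, DMF) to (2-iodo-5-methylphenoxy)tri(propan-2-yl)silane F1.
- Iodine–magnesium exchange (iPrMgCl·LiCl, THF, −20 °C) gives [4-methyl-2-(triisopropylsilyloxy)phenyl]magnesium chloride F2.
- Under CuI catalysis F2 adds anti across the chloromagnesium alkoxide of prop-2-yn-1-ol (C#CCO, deprotonated beforehand with iPrMgCl), aryl going to the internal carbon. This copper-catalysed anti-carbomagnesiation of propargyl alcohol gives the chelated alkenylmagnesium alkoxide 4-[4-methyl-2-(triisopropylsilyloxy)phenyl]-2,5-dihydro-1,2-oxamagnesole F3.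
- Iodine at −20 °C converts it into (2Z)-3-iodo-2-[4-methyl-2-(triisopropylsilyloxy)phenyl]prop-2-en-1-ol F4, in which iodine is cis to CH2OH.
- Silylation (tBuMe2SiCl, imidazole, CH2Cl2) gives tert-butyl{[(2Z)-3-iodo-2-[4-methyl-2-(triisopropylsilyloxy)phenyl]prop-2-en-1-yl]oxy}dimethylsilane F5.
- Stereoretentive Ullmann-type O-vinylation of 7 with F5 (CuI, 3,4,7,8-tetramethyl-1,10-phenanthroline, Cs2CO3, toluene, 80 °C) should give the bis-silyl ether of the target F6.
- Bu4NF in THF at 0 °C then removes both silyl groups to give 18.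

Step 6. Double substitution at silicon may give symmetrical diaryloxy- or dialkoxysilanes, and the γ-alkoxyallyl alcohol may ionise and decompose on contact with HCl or the chlorosilane. The fallback introduces silicon as a monofunctional hydrosilane and activates it without HCl. It sets out from 12 and comes back at 14.
- 12 is silylated with iPr2SiHCl and Et3N in CH2Cl2 to give (2-iodo-5-methylphenoxy)di(propan-2-yl)silane F7, which can be purified.
- N-bromosuccinimide in CH2Cl2 at 0 °C converts Si–H into Si–Br, giving bromo(2-iodo-5-methylphenoxy)di(propan-2-yl)silane F8.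
- F8 is added directly to 11, Et3N and DMAP at 0 °C to give 14.

Step 2. Cationic dimerisation at the C3=C4 bond of the chromene, or Lewis-acid cleavage of the C7 methyl ether next to the new ketone, may outrun C-acylation. The fallback avoids a strong Lewis acid. It sets out from 5 and comes back at 6.
- Vilsmeier–Haack formylation (POCl3, DMF, 0 °C → rt, then aqueous NaOAc) gives 7-methoxy-2,2-dimethyl-2H-chromene-6-carbaldehyde F9.
- MeMgBr in THF at 0 °C gives racemic 1-(7-methoxy-2,2-dimethyl-2H-chromen-6-yl)ethan-1-ol F10.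
- MnO2 in CH2Cl2 at rt oxidises the benzylic alcohol to 6.

Further compounds
F1 | step 7 | (2-iodo-5-methylphenoxy)tri(propan-2-yl)silane | Cc1ccc(I)c(O[Si](C(C)C)(C(C)C)C(C)C)c1
F2 | step 7 | [4-methyl-2-(triisopropylsilyloxy)phenyl]magnesium chloride | Cc1ccc([Mg]Cl)c(O[Si](C(C)C)(C(C)C)C(C)C)c1
F3 | step 7 | 4-[4-methyl-2-(triisopropylsilyloxy)phenyl]-2,5-dihydro-1,2-oxamagnesole | Cc1ccc(C2=C[Mg]OC2)c(O[Si](C(C)C)(C(C)C)C(C)C)c1
F4 | step 7 | (2Z)-3-iodo-2-[4-methyl-2-(triisopropylsilyloxy)phenyl]prop-2-en-1-ol | I/C=C(\CO)c1ccc(C)cc1O[Si](C(C)C)(C(C)C)C(C)C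
F5 | step 7 | tert-butyl{[(2Z)-3-iodo-2-[4-methyl-2-(triisopropylsilyloxy)phenyl]prop-2-en-1-yl]oxy}dimethylsilane | I/C=C(\CO[Si](C)(C)C(C)(C)C)c1ccc(C)cc1O[Si](C(C)C)(C(C)C)C(C)C
F6 | step 7 | bis-silyl ether of 18 (phenol as triisopropylsilyl ether, CH2OH as tert-butyldimethylsilyl ether; (S), (Z)) | COc1cc2c(cc1[C@H](C)O/C=C(\CO[Si](C)(C)C(C)(C)C)c1ccc(C)cc1O[Si](C(C)C)(C(C)C)C(C)C)C=CC(C)(C)O2
F7 | step 6 | (2-iodo-5-methylphenoxy)di(propan-2-yl)silane | Cc1ccc(I)c(O[SiH](C(C)C)C(C)C)c1
F8 | step 6 | bromo(2-iodo-5-methylphenoxy)di(propan-2-yl)silane | Cc1ccc(I)c(O[Si](Br)(C(C)C)C(C)C)c1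
F9 | step 2 | 7-methoxy-2,2-dimethyl-2H-chromene-6-carbaldehyde | COc1cc2c(cc1C=O)C=CC(C)(C)O2
F10 | step 2 | racemic 1-(7-methoxy-2,2-dimethyl-2H-chromen-6-yl)ethan-1-ol | COc1cc2c(cc1C(C)O)C=CC(C)(C)O2
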